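**Strategy**

Everything rests on cutting the tetrahydrofuran ring (O1, C2 aryl, C3 CH2OH, C4 aroyl, C5) at O1–C2 and C3–C4. The key step exploits that O1 is β to the C3 hydroxymethyl carbon (an oxa-Michael/α-alkylation retron of a cinnamaldehyde) and that C5–C4 with its acyl carbon is an opened 2-(1-arylvinyl)oxirane. One dual-catalytic operation (zerovalent palladium, chiral secondary amine) should release the epoxide strain, join both fragments by formal [3+2] annulation and set the three ring stereocentres; the vinyl group is later cleaved to the ketone. Precursors: a silylated sinapaldehyde that already carries the erythro arylglycerol β-ether (magnesium-catalysed anti-aldol) and a racemic aryl vinyl epoxide.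

Key step: step 11

Assumption: compounds 1, 3, 4, 10, 13 and 15 are taken as purchasable; the (S)-aminocatalyst and the (S)-auxiliary are assigned from the usual steric-shielding and chelate models, not from experiment.

Abbreviations and numbering: ArA = 4-{[(1R,2S)-1,3-bis(tert-butyldimethylsilyloxy)-1-(3-methoxy-4-triisopropylsilyloxyphenyl)propan-2-yl]oxy}-3,5-dimethoxyphenyl; ArB = 3,5-dimethoxy-4-(triisopropylsilyloxy)phenyl. The tetrahydrofuran is numbered O1, C2 (aryl), C3 (CH2OH carbon), C4 (acyl carbon), C5 throughout.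

**Route**

Step 1
Reactants: 1 vanillin (4-hydroxy-3-methoxybenzaldehyde)
Product: 2 3-methoxy-4-(triisopropylsilyloxy)benzaldehyde
Conditions: TIPSCl, imidazole, DMF, rt
Reagents that add atoms: chlorotriisopropylsilane, CC(C)[Si](Cl)(C(C)C)C(C)C
Why: Imidazole-promoted silylation of the phenol; the bulky silyl ether should survive the later basic cross-coupling and leave with fluoride at the end.

Step 2
Reactants: 3 4-bromo-2,6-dimethoxyphenol; 4 (S)-4-benzyl-3-(chloroacetyl)oxazolidin-2-one
Product: 5 (S)-4-benzyl-3-[(4-bromo-2,6-dimethoxyphenoxy)acetyl]oxazolidin-2-one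
Conditions: K2CO3, NaI (cat.), acetone, rt to 45 °C
Reagents that add atoms: none
Why: Williamson etherification (with Finkelstein assistance): the phenoxide displaces the activated α-chloride and installs the future β-aryl ether oxygen without touching the auxiliary.

Step 3
Reactants: 5 (S)-4-benzyl-3-[(4-bromo-2,6-dimethoxyphenoxy)acetyl]oxazolidin-2-one; 2 3-methoxy-4-(triisopropylsilyloxy)benzaldehyde
Product: 7 (S)-4-benzyl-3-[(2R,3R)-2-(4-bromo-2,6-dimethoxyphenoxy)-3-hydroxy-3-(3-methoxy-4-triisopropylsilyloxyphenyl)propanoyl]oxazolidin-2-one, via aldol trimethylsilyl ether 6 (not isolated)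
Conditions: MgCl2 (20 mol%), Et3N, TMSCl, EtOAc, rt; then TFA (cat.), MeOH, rt
Reagents that add atoms: chlorotrimethylsilane, C[Si](C)(C)Cl (adds the silyl group of 6, which the methanolysis removes again; nothing from it stays in 7)
Why: Magnesium-halide-catalysed direct anti-aldol of an N-acyloxazolidinone (soft enolisation, silyl trapping), in which the magnesium-chelated Z-enolate should react on the face away from the benzyl group to give the anti (erythro) 2R,3R adduct, with the α-configuration opposite to that of the boron syn-aldol.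

Step 4
Reactants: 7 the anti-aldol imide
Product: 8 (1R,2S)-2-(4-bromo-2,6-dimethoxyphenoxy)-1-(3-methoxy-4-triisopropylsilyloxyphenyl)propane-1,3-diol
Conditions: LiBH4, MeOH (1 equiv), THF, 0 °C
Reagents that add atoms: none
Why: Reductive cleavage of the imide gives the primary alcohol and releases the auxiliary without touching either stereocentre (the ether carbon changes from R to S only because the CIP priorities change).

Step 5
Reactants: 8 the erythro 1,3-diol
Product: 9 ArA–Br (5-bromo-1,3-dimethoxybenzene carrying at C2 the bis-silylated (1R,2S)-glycerol ether defined above)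
Conditions: TBSOTf, 2,6-lutidine, CH2Cl2, −78 to 0 °C
Reagents that add atoms: tert-butyldimethylsilyl triflate, CC(C)(C)[Si](C)(C)OS(=O)(=O)C(F)(F)F
Why: Silyl triflate with a hindered base silylates both the primary and the hindered benzylic hydroxyl, so that no free OH can compete as a nucleophile in the key step.

Step 6
Reactants: 9 ArA–Br; 10 acrolein diethyl acetal (3,3-diethoxyprop-1-ene)
Product: 12 (E)-3-(ArA)prop-2-enal, via cinnamaldehyde diethyl acetal 11 (not isolated)
Conditions: Pd(OAc)2 (3 mol%), n-Bu4NOAc, K2CO3, KCl, DMF, 90 °C; then aq. oxalic acid, THF, rt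
Reagents that add atoms: water, O
Why: Heck reaction of the unhindered aryl bromide with the acrolein acetal under phase-transfer conditions should give the E-cinnamaldehyde acetal, which mild aqueous acid unmasks to the E-enal.

Step 7
Reactants: 13 2,6-dimethoxy-4-(4,4,5,5-tetramethyl-1,3,2-dioxaborolan-2-yl)phenol
Product: 14 ArB–B(pin) (the triisopropylsilyl ether of 13)
Conditions: TIPSOTf, 2,6-lutidine, CH2Cl2, 0 °C to rt
Reagents that add atoms: triisopropylsilyl triflate, CC(C)[Si](OS(=O)(=O)C(F)(F)F)(C(C)C)C(C)C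
Why: The reactive silyl triflate is needed to silylate the doubly ortho-substituted phenol; the boronate is inert to it.

Step 8
Reactants: 14 ArB–B(pin); 15 2-bromoprop-2-en-1-ol
Product: 16 2-(ArB)prop-2-en-1-ol
Conditions: PdCl2(dppf) (3 mol%), K3PO4, 1,4-dioxane/H2O, 80 °C
Reagents that add atoms: none
Why: Suzuki–Miyaura coupling of the aryl boronate with the vinyl bromide builds the 1,1-disubstituted alkene whose internal carbon later becomes the ketone carbon.

Step 9
Reactants: 16 2-(ArB)prop-2-en-1-ol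
Product: 17 2-(ArB)prop-2-enal
Conditions: activated MnO2, CH2Cl2, rt
Reagents that add atoms: none
Why: Chemoselective oxidation of the allylic alcohol; the polymerisation-prone 2-arylacrolein is used at once.

Step 10
Reactants: 17 2-(ArB)prop-2-enal
Product: 18 rac-2-[1-(ArB)ethenyl]oxirane
Conditions: Me3S+ I−, KOt-Bu, DMSO/THF, 0 °C to rt
Reagents that add atoms: trimethylsulfonium iodide, C[S+](C)C.[I-]
Why: Corey–Chaykovsky epoxidation: the unstabilised sulfonium ylide adds 1,2 to the enal and closes the oxirane, whose stereocentre is later erased in the π-allyl complex, so the racemate suffices.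

Step 11
Reactants: 12 (E)-3-(ArA)prop-2-enal; 18 rac-2-[1-(ArB)ethenyl]oxirane
Product: 20 [(2S,3R,4R)-2-(ArA)-4-[1-(ArB)ethenyl]tetrahydrofuran-3-yl]methanol, via tetrahydrofuran-3-carbaldehyde 19 (not isolated)
Conditions: Pd(PPh3)4 (5 mol%), (S)-α,α-diphenylprolinol trimethylsilyl ether (20 mol%), PhCO2H (20 mol%), THF, rt; then NaBH4, MeOH, 0 °C
Reagents that add atoms: none
Why: Proposed new method: zerovalent palladium opens the strained vinyl oxirane 18 to a zwitterionic 2-aryl-π-allylpalladium alkoxide while the amine turns enal 12 into an iminium ion; the alkoxide adds to the iminium β-carbon (oxa-Michael, O1–C2), the resulting enamine carbon C3 alkylates the tethered allyl terminus C4 (C3–C4), hydrolysis releases aldehyde 19 and both catalysts, and NaBH4 reduces 19 in the same flask to block retro-oxa-Michael opening. The closest known reaction types are the palladium-catalysed formal [3+2] cycloaddition of vinyl oxiranes with doubly activated alkenes and the synergistic palladium/secondary-amine [3+2] annulation of vinylcyclopropanes with enals, which this step merges on an oxygen zwitterion. The only ring closed is the tetrahydrofuran, by a 5-exo allylic alkylation (C3 attacks the internal allyl carbon; 7-endo attack on the CH2 terminus is disfavoured). C2 is set by the catalyst, whose diphenyl(silyloxy)methyl group shields one face of the E-iminium so that oxygen should add to the Si face and give 2S; C3 and C4 follow from the ring closure, which should place the formyl and arylvinyl groups trans to their neighbours, C3 staying correctable by enamine epimerisation and C4 again after step 12, when it becomes α to the ketone. The step needs β- over carbonyl attack of the alkoxide, internal over terminal allyl attack and face selectivity at C2; iminium activation of the β-aryl enal, the three-atom O1–C5–C4 tether and the π–σ–π equilibration of the allyl complex (both enantiomers of 18 converge) should secure them.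

Step 12
Reactants: 20 the 4-(1-arylethenyl)tetrahydrofuran-3-ylmethanol
Product: 22 (ArB)[(2S,3R,4S)-2-(ArA)-3-(hydroxymethyl)tetrahydrofuran-4-yl]methanone, via vicinal diol 21 (not isolated)
Conditions: OsO4 (2 mol%), NaIO4, 2,6-lutidine, 1,4-dioxane/H2O, rt
Reagents that add atoms: sodium periodate, [Na+].[O-]I(=O)(=O)=O (its oxygen reaches the product through catalytic OsO4, O=[Os](=O)(=O)=O)
Why: Lemieux–Johnson oxidation (osmium-catalysed dihydroxylation, then periodate glycol cleavage) of the only alkene unveils the aryl ketone, and C4, now α to the carbonyl and trans to C3, sits in its thermodynamically preferred configuration.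

Step 13
Reactants: 22 the fully silylated ketone
Product: 23 (4-hydroxy-3,5-dimethoxyphenyl)[(2S,3R,4S)-2-(4-{[(1R,2S)-1,3-dihydroxy-1-(4-hydroxy-3-methoxyphenyl)propan-2-yl]oxy}-3,5-dimethoxyphenyl)-3-(hydroxymethyl)tetrahydrofuran-4-yl]methanone (CNP0236429.1)
Conditions: TBAF, AcOH (1 equiv per fluoride), THF, 0 °C to rt
Reagents that add atoms: none
Why: Buffered fluoride should cleave the two aryl and two alkyl silyl ethers in one operation, while acetic acid keeps the medium too weakly basic for retro-oxa-Michael opening or epimerisation of the β-alkoxy ketone.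

**Compound list**

1 | vanillin | COc1cc(C=O)ccc1O | starting material
2 | 3-methoxy-4-(triisopropylsilyloxy)benzaldehyde | COc1cc(C=O)ccc1O[Si](C(C)C)(C(C)C)C(C)C | intermediate
3 | 4-bromo-2,6-dimethoxyphenol | COc1cc(Br)cc(OC)c1O | starting material
4 | (S)-4-benzyl-3-(chloroacetyl)oxazolidin-2-one | ClCC(=O)N1C(=O)OC[C@@H]1Cc1ccccc1 | starting material
5 | (S)-4-benzyl-3-[(4-bromo-2,6-dimethoxyphenoxy)acetyl]oxazolidin-2-one | COc1cc(Br)cc(OC)c1OCC(=O)N1C(=O)OC[C@@H]1Cc1ccccc1 | intermediate
6 | trimethylsilyl ether of 7 (2R,3R) | COc1cc([C@@H](O[Si](C)(C)C)[C@H](C(=O)N2C(=O)OC[C@@H]2Cc2ccccc2)Oc2c(OC)cc(Br)cc2OC)ccc1O[Si](C(C)C)(C(C)C)C(C)C | intermediate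
7 | (S)-4-benzyl-3-[(2R,3R)-2-(4-bromo-2,6-dimethoxyphenoxy)-3-hydroxy-3-(3-methoxy-4-triisopropylsilyloxyphenyl)propanoyl]oxazolidin-2-one | COc1cc([C@@H](O)[C@H](C(=O)N2C(=O)OC[C@@H]2Cc2ccccc2)Oc2c(OC)cc(Br)cc2OC)ccc1O[Si](C(C)C)(C(C)C)C(C)C | intermediate
8 | (1R,2S)-2-(4-bromo-2,6-dimethoxyphenoxy)-1-(3-methoxy-4-triisopropylsilyloxyphenyl)propane-1,3-diol | COc1cc([C@@H](O)[C@H](CO)Oc2c(OC)cc(Br)cc2OC)ccc1O[Si](C(C)C)(C(C)C)C(C)C | intermediate
9 | ArA–Br, bis(tert-butyldimethylsilyl) ether of 8 | COc1cc([C@@H](O[Si](C)(C)C(C)(C)C)[C@H](CO[Si](C)(C)C(C)(C)C)Oc2c(OC)cc(Br)cc2OC)ccc1O[Si](C(C)C)(C(C)C)C(C)C | intermediate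
10 | acrolein diethyl acetal | C=CC(OCC)OCC | starting material
11 | (E)-1-(ArA)-3,3-diethoxyprop-1-ene | COc1cc([C@@H](O[Si](C)(C)C(C)(C)C)[C@H](CO[Si](C)(C)C(C)(C)C)Oc2c(OC)cc(/C=C/C(OCC)OCC)cc2OC)ccc1O[Si](C(C)C)(C(C)C)C(C)C | intermediate
12 | (E)-3-(ArA)prop-2-enal | COc1cc([C@@H](O[Si](C)(C)C(C)(C)C)[C@H](CO[Si](C)(C)C(C)(C)C)Oc2c(OC)cc(/C=C/C=O)cc2OC)ccc1O[Si](C(C)C)(C(C)C)C(C)C | intermediate
13 | 2,6-dimethoxy-4-(4,4,5,5-tetramethyl-1,3,2-dioxaborolan-2-yl)phenol | COc1cc(B2OC(C)(C)C(C)(C)O2)cc(OC)c1O | starting material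
14 | ArB–B(pin), triisopropylsilyl ether of 13 | COc1cc(B2OC(C)(C)C(C)(C)O2)cc(OC)c1O[Si](C(C)C)(C(C)C)C(C)C | intermediate
15 | 2-bromoprop-2-en-1-ol | OCC(Br)=C | starting material
16 | 2-(ArB)prop-2-en-1-ol | C=C(CO)c1cc(OC)c(O[Si](C(C)C)(C(C)C)C(C)C)c(OC)c1 | intermediate
17 | 2-(ArB)prop-2-enal | C=C(C=O)c1cc(OC)c(O[Si](C(C)C)(C(C)C)C(C)C)c(OC)c1 | intermediate
18 | rac-2-[1-(ArB)ethenyl]oxirane | C=C(C1CO1)c1cc(OC)c(O[Si](C(C)C)(C(C)C)C(C)C)c(OC)c1 | intermediate
19 | (2S,3S,4R)-2-(ArA)-4-[1-(ArB)ethenyl]tetrahydrofuran-3-carbaldehyde | COc1cc([C@@H](O[Si](C)(C)C(C)(C)C)[C@H](CO[Si](C)(C)C(C)(C)C)Oc2c(OC)cc([C@H]3OC[C@@H](C(=C)c4cc(OC)c(O[Si](C(C)C)(C(C)C)C(C)C)c(OC)c4)[C@@H]3C=O)cc2OC)ccc1O[Si](C(C)C)(C(C)C)C(C)C | intermediate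
20 | [(2S,3R,4R)-2-(ArA)-4-[1-(ArB)ethenyl]tetrahydrofuran-3-yl]methanol | COc1cc([C@@H](O[Si](C)(C)C(C)(C)C)[C@H](CO[Si](C)(C)C(C)(C)C)Oc2c(OC)cc([C@H]3OC[C@@H](C(=C)c4cc(OC)c(O[Si](C(C)C)(C(C)C)C(C)C)c(OC)c4)[C@@H]3CO)cc2OC)ccc1O[Si](C(C)C)(C(C)C)C(C)C | intermediate
21 | 1-(ArB)-1-[(2S,3R,4S)-2-(ArA)-3-(hydroxymethyl)tetrahydrofuran-4-yl]ethane-1,2-diol (both epimers at the carbinol carbon) | COc1cc([C@@H](O[Si](C)(C)C(C)(C)C)[C@H](CO[Si](C)(C)C(C)(C)C)Oc2c(OC)cc([C@H]3OC[C@@H](C(O)(CO)c4cc(OC)c(O[Si](C(C)C)(C(C)C)C(C)C)c(OC)c4)[C@@H]3CO)cc2OC)ccc1O[Si](C(C)C)(C(C)C)C(C)C | intermediate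
22 | (ArB)[(2S,3R,4S)-2-(ArA)-3-(hydroxymethyl)tetrahydrofuran-4-yl]methanone | COc1cc([C@@H](O[Si](C)(C)C(C)(C)C)[C@H](CO[Si](C)(C)C(C)(C)C)Oc2c(OC)cc([C@H]3OC[C@@H](C(=O)c4cc(OC)c(O[Si](C(C)C)(C(C)C)C(C)C)c(OC)c4)[C@@H]3CO)cc2OC)ccc1O[Si](C(C)C)(C(C)C)C(C)C | intermediate
23 | CNP0236429.1, (2S,3R,4S)-tetrahydrofuran with (1R,2S) side chain | COc1cc([C@@H](O)[C@H](CO)Oc2c(OC)cc([C@H]3OC[C@@H](C(=O)c4cc(OC)c(O)c(OC)c4)[C@@H]3CO)cc2OC)ccc1O | target

**Totals and risks**

Total step count: 13. Longest linear sequence: 8 steps (steps 2, 3, 4, 5, 6, 11, 12, 13).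

Steps most likely to fail:

1. Step 11 (proposed new method). The ring-opened allyl alkoxide may isomerise to carbonyl compounds by β-hydride elimination, the alkoxide may attack the carbonyl carbon instead of the β-carbon, the amine may be N-allylated irreversibly, or face control at C2 may be weak. The fallback sets out from bromide 9 and returns at alcohol 20, using known chemistry. Palladium-catalysed reductive carbonylation (Pd(OAc)2, di(1-adamantyl)-n-butylphosphine, CO/H2, TMEDA, toluene, 100 °C) should give the benzaldehyde F1. Knoevenagel condensation with Meldrum's acid (pyrrolidine/AcOH cat., benzene, rt) should give the arylidene Meldrum's acid F2, a doubly activated alkene of the class for which the palladium-catalysed [3+2] cycloaddition with vinyl oxiranes is established. Reaction of F2 with 18 (Pd2(dba)3, a C2-symmetric diaminocyclohexane-derived bisphosphine chosen by screening, THF, rt) should form the same two bonds and give the spiro cycloadduct F3, the ligand now carrying the absolute control and the 2,4-cis isomer being separated if necessary. Methanolysis with decarboxylation (MeOH, pyridine, heat; then NaOMe, MeOH for equilibration) should give the all-trans methyl ester F4, and i-Bu2AlH (CH2Cl2, −78 to 0 °C) should reduce it to 20.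

2. Step 3. Soft enolisation of the α-aryloxy imide may be slow, or a competing chelate through the aryl ether oxygen may erode the anti selectivity. The fallback sets out from imide 5 and returns at aldol 7. Bu2BOTf and i-Pr2NEt (CH2Cl2, 0 °C) should give the Z-configured dibutylboron enolate F5; this is added at −78 °C to aldehyde 2 precomplexed with Et2AlCl. The externally activated aldehyde reacts through an open transition state on the internally chelated boron enolate, a known route to the same anti adduct with the same α-configuration; aqueous oxidative work-up should give 7.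

3. Step 6. β-Hydride elimination toward the acetal carbon would lead to the saturated ester after hydrolysis, and the hot basic medium may strip silyl ethers. The fallback sets out from bromide 9 and returns at enal 12. Suzuki–Miyaura coupling of 9 with commercial (E)-2-(3,3-diethoxyprop-1-en-1-yl)-4,4,5,5-tetramethyl-1,3,2-dioxaborolane (PdCl2(dppf), K3PO4, 1,4-dioxane/H2O, 80 °C) should give acetal 11 with alkene position and geometry fixed by the reagent, and the same mild hydrolysis gives 12; no compound outside the list is made (F0).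

**Further compounds**

F1 | step 11 | ArA–CHO, 4-{[(1R,2S)-1,3-bis(tert-butyldimethylsilyloxy)-1-(3-methoxy-4-triisopropylsilyloxyphenyl)propan-2-yl]oxy}-3,5-dimethoxybenzaldehyde | COc1cc([C@@H](O[Si](C)(C)C(C)(C)C)[C@H](CO[Si](C)(C)C(C)(C)C)Oc2c(OC)cc(C=O)cc2OC)ccc1O[Si](C(C)C)(C(C)C)C(C)C
F2 | step 11 | 5-[(ArA)methylidene]-2,2-dimethyl-1,3-dioxane-4,6-dione | COc1cc([C@@H](O[Si](C)(C)C(C)(C)C)[C@H](CO[Si](C)(C)C(C)(C)C)Oc2c(OC)cc(C=C3C(=O)OC(C)(C)OC3=O)cc2OC)ccc1O[Si](C(C)C)(C(C)C)C(C)C
F3 | step 11 | (1R,4S)-1-(ArA)-4-[1-(ArB)ethenyl]-8,8-dimethyl-2,7,9-trioxaspiro[4.5]decane-6,10-dione | COc1cc([C@@H](O[Si](C)(C)C(C)(C)C)[C@H](CO[Si](C)(C)C(C)(C)C)Oc2c(OC)cc([C@H]3OC[C@@H](C(=C)c4cc(OC)c(O[Si](C(C)C)(C(C)C)C(C)C)c(OC)c4)C35C(=O)OC(C)(C)OC5=O)cc2OC)ccc1O[Si](C(C)C)(C(C)C)C(C)C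
F4 | step 11 | methyl (2S,3S,4R)-2-(ArA)-4-[1-(ArB)ethenyl]tetrahydrofuran-3-carboxylate | COc1cc([C@@H](O[Si](C)(C)C(C)(C)C)[C@H](CO[Si](C)(C)C(C)(C)C)Oc2c(OC)cc([C@H]3OC[C@@H](C(=C)c4cc(OC)c(O[Si](C(C)C)(C(C)C)C(C)C)c(OC)c4)[C@@H]3C(=O)OC)cc2OC)ccc1O[Si](C(C)C)(C(C)C)C(C)C
F5 | step 3 | (Z)-dibutylboron enolate of imide 5 | CCCCB(CCCC)O/C(=C\Oc1c(OC)cc(Br)cc1OC)N1C(=O)OC[C@@H]1Cc1ccccc1
F0 | step 6 | none | none
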